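Cuts: the pyran O1–C2 bond (back to an ortho-prenylphenol), then the C6 ketone (back to a silyl-masked carbinol). Next the benzene ring is cut at C6–C7, C4a–C5 and C7–C8 (back to a 1-methoxyalkyne and a 3-silyloxycyclobutenone), and last the cyclobutenone (back to a siloxyalkyne and ketene).
Enabling feature: the chromene benzene ring C4a–C5–C6–C7–C8–C8a has oxygen on every second carbon, each one different (C5 OMe, C7 OH, C8a pyran O), carbon chains on C6 and C4a, and H on C8. A vinylketene/ynol ether benzannulation gives exactly this pattern: C7–OH from the ketene carbonyl, C5–OMe from the alkyne, C8a–O from the 3-oxygen of the cyclobutenone.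
Ring order (forward): the four-membered ring comes first and serves only as a strained carrier. The benzene ring follows in the benzannulation, and the pyran ring closes last by oxidative closure onto the one phenol that neighbours the prenyl group.
Stereochemistry: the target has no stereocentre. One carbinol centre is carried as a racemate and disappears on oxidation, and the C3=C4 alkene is cis because it lies in the six-membered ring.

Key step: step 7

Remark: arene positions are given in 2H-chromene numbering (O1, C2, C3, C4, C4a, C5–C8, C8a) throughout, also before the pyran exists; every carbinol-bearing compound is racemic.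

Step 1
Reactants: 1 chloroacetaldehyde dimethyl acetal; 2 4-methoxyphenylacetaldehyde
Product: 4 4-methoxy-1-(4-methoxyphenyl)but-3-yn-2-ol (racemic), via lithium methoxyacetylide 3 (not isolated)
Conditions: Et2NH, n-BuLi, THF, 0 °C; 1, 0 °C; then 2, −78 → −30 °C; pH 7 phosphate buffer
Reagents that add atoms: none
Why: Three equivalents of LiNEt2 convert the chloroacetal by two β-eliminations and a deprotonation into the methoxyacetylide (an established in situ source), and its 1,2-addition to the aldehyde at low temperature should outrun enolisation; the new carbinol centre forms as a racemate and is erased later.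

Step 2
Reactants: 4 4-methoxy-1-(4-methoxyphenyl)but-3-yn-2-ol
Product: 5 triethyl{[4-methoxy-1-(4-methoxyphenyl)but-3-yn-2-yl]oxy}silane (racemic)
Conditions: TESCl, imidazole, DMAP (cat.), CH2Cl2, 0 °C; chromatography on Et3N-washed silica
Reagents that add atoms: chlorotriethylsilane CC[Si](Cl)(CC)CC
Why: Routine O-silylation in basic medium avoids the acid-triggered Meyer–Schuster rearrangement of the alkoxyalkynyl carbinol, and the triethylsilyl group is chosen because it tolerates neutral heating yet can later be removed by buffered HF beside an aryl triisopropylsilyl ether.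

Step 3
Reactants: 6 prenyl bromide (1-bromo-3-methylbut-2-ene); 7 ethynyltrimethylsilane
Product: 9 trimethyl(5-methylhex-4-en-1-yn-1-yl)silane, via alkynylmagnesium bromide 8 (not isolated)
Conditions: 7, EtMgBr, THF, 0 → 40 °C; CuBr·SMe2 (5 mol %), then 6, 0 °C → rt
Reagents that add atoms: none
Why: Copper-catalysed allylation of an alkynyl Grignard reagent should attack the unhindered primary terminus of prenyl bromide (SN2 rather than SN2′) and give the skipped enyne, while the silyl cap rules out double alkylation.

Step 4
Reactants: 9 trimethyl(5-methylhex-4-en-1-yn-1-yl)silane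
Product: 10 5-methylhex-4-en-1-yne
Conditions: K2CO3 (0.2 equiv), MeOH, rt; extraction into pentane, careful distillation
Reagents that add atoms: none
Why: Base-catalysed methanolysis of the alkynyl–SiMe3 bond (protiodesilylation) is mild enough not to isomerise the 1,4-enyne to an allene or a conjugated enyne.

Step 5
Reactants: 10 5-methylhex-4-en-1-yne
Product: 13 triisopropyl[(5-methylhex-4-en-1-yn-1-yl)oxy]silane, via lithium acetylide 11 (not isolated), via lithium ynolate 12 (not isolated)
Conditions: t-BuOOH (decane solution), LiN(SiMe3)2 (2.1 equiv), THF, −78 → 0 °C; then TIPSOTf, −78 → 0 °C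
Reagents that add atoms: tert-butyl hydroperoxide CC(C)(C)OO (the oxygen atom); triisopropylsilyl triflate CC(C)[Si](OS(=O)(=O)C(F)(F)F)(C(C)C)C(C)C
Why: Oxidation of a lithium acetylide by lithium tert-butyl peroxide to the ynolate, followed by O-silylation with a bulky silyl triflate, is the standard one-pot entry to isolable siloxyalkynes, and the unactivated trisubstituted alkene is inert to the nucleophilic peroxide.

Step 6
Reactants: 13 triisopropyl[(5-methylhex-4-en-1-yn-1-yl)oxy]silane; 14 acetyl chloride
Product: 16 2-(3-methylbut-2-en-1-yl)-3-(triisopropylsilyloxy)cyclobut-2-en-1-one, via ketene 15 (not isolated)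
Conditions: 14 (3 equiv, syringe pump), Et3N (3.3 equiv), CH2Cl2, 0 °C → rt
Reagents that add atoms: none
Why: In the known [2+2] cycloaddition of ketenes with siloxyalkynes the alkyne carbon remote from oxygen attacks the ketene carbonyl carbon, so the prenyl group ends at C2 and the silyloxy group at C3 of the cyclobutenone, while the isolated alkene does not react with unsubstituted ketene.

Step 7
Reactants: 5 triethyl{[4-methoxy-1-(4-methoxyphenyl)but-3-yn-2-yl]oxy}silane; 16 2-(3-methylbut-2-en-1-yl)-3-(triisopropylsilyloxy)cyclobut-2-en-1-one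
Product: 21 3-methoxy-2-[2-(4-methoxyphenyl)-1-(triethylsilyloxy)ethyl]-4-(3-methylbut-2-en-1-yl)-5-(triisopropylsilyloxy)phenol (racemic), via vinylketene 17 (not isolated), via vinylcyclobutenone 18 (not isolated), via dienylketene 19 (not isolated), via cyclohexadienone 20 (not isolated)
Conditions: 5 (1.3 equiv), toluene (0.4 M, degassed), sealed tube, 110 °C, then 135 °C until 18 is consumed
Reagents that add atoms: none
Why: Heat opens the strained enone 16 by 4π electrocyclic cleavage of its C(=O)–CH2 bond to vinylketene 17, whose ketene unit adds to ynol ether 5 in a [2+2] cycloaddition (new bonds C6–C7 and C4a–C5) to give vinylcyclobutenone 18; a second 4π opening (C7–C4a breaks) gives dienylketene 19, 6π electrocyclisation (new bond C7–C8) gives dienone 20, and enolisation delivers phenol 21. The closest known reaction is the Danheiser benzannulation of cyclobutenones with alkoxy- and siloxyalkynes, applied here to a 3-silyloxycyclobutenone and an ynol ether that bears a propargylic silyl ether. The transient four-membered ring closes by [2+2] cycloaddition and the benzene ring by 6π electrocyclic closure of the dienylketene, with relief of ring strain and aromatisation as driving forces. No stereocentre of the target is made: the carbinol centre is carried as a racemate, and the quaternary carbon of 18 vanishes in the second ring opening, which is reversible, so only the dienylketene geometry able to cyclise is drained. The selectivity needed is the orientation of the [2+2] step, and the polarisation of 5 secures it: the alkyne carbon remote from OMe is the nucleophile and bonds to the ketene carbonyl carbon, which puts OMe on C5 (meta to the new C7 hydroxyl and next to the prenyl-bearing C4a), the masked acyl chain on C6, the silyloxy group on C8a and H on C8. The methyl ynol ether has no β-hydrogen for retro-ene loss, the neutral medium should leave both silyl ethers intact, and the single CH2 between ketene and prenyl alkene is too short for an intramolecular cycloaddition.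

Step 8
Reactants: 21 benzannulation phenol (C7 OH, C8a OTIPS, carbinol OTES)
Product: 22 2-[1-hydroxy-2-(4-methoxyphenyl)ethyl]-3-methoxy-4-(3-methylbut-2-en-1-yl)-5-(triisopropylsilyloxy)phenol (racemic)
Conditions: HF·pyridine, excess pyridine, THF, 0 °C; NaHCO3 work-up; used crude
Reagents that add atoms: none
Why: Acidic fluoride cleaves alkyl silyl ethers faster than aryl silyl ethers and a triethylsilyl group far faster than a triisopropylsilyl group, so buffered HF·pyridine should free only the carbinol, with the excess pyridine holding back ionisation of the electron-rich benzylic position.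

Step 9
Reactants: 22 ortho-hydroxybenzylic alcohol
Product: 23 1-[2-hydroxy-6-methoxy-5-(3-methylbut-2-en-1-yl)-4-(triisopropylsilyloxy)phenyl]-2-(4-methoxyphenyl)ethan-1-one
Conditions: activated MnO2 (excess), CH2Cl2, rt
Reagents that add atoms: none
Why: MnO2 oxidation of benzylic alcohols is known to convert ortho-hydroxybenzylic carbinols to ortho-hydroxyaryl ketones; the product is stabilised by the C7–OH···O=C hydrogen bond, and the only stereocentre of the route is erased here.

Step 10
Reactants: 23 silyl-protected deoxybenzoin
Product: 24 1-[2,4-dihydroxy-6-methoxy-5-(3-methylbut-2-en-1-yl)phenyl]-2-(4-methoxyphenyl)ethan-1-one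
Conditions: Bu4NF (1.2 equiv), AcOH (1.2 equiv), THF, 0 °C
Reagents that add atoms: none
Why: Fluoride cleavage of an aryl silyl ether is fast and general, and the acetic acid buffer keeps the phenoxide and the acidic ketone CH2 from base-induced side reactions.

Step 11
Reactants: 24 2,4-dihydroxy-6-methoxy-5-prenyl deoxybenzoin
Product: 26 1-(7-hydroxy-5-methoxy-2,2-dimethyl-2H-chromen-6-yl)-2-(4-methoxyphenyl)ethan-1-one (target), via ortho-quinone methide 25 (not isolated)
Conditions: DDQ (1.2 equiv), toluene, 80 °C
Reagents that add atoms: none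
Why: In the well-used DDQ cyclodehydrogenation of ortho-prenylphenols, hydride abstraction from the benzylic-allylic CH2 gives quinone methide 25, which closes the pyran by oxa-6π electrocyclisation; the prenyl group lies between OMe and the C8a hydroxyl, so only one chromene can form, and the ketone CH2 is protected by the adjacent carbonyl, which disfavours hydride loss there.

Compound list
1 | chloroacetaldehyde dimethyl acetal | COC(OC)CCl | starting material
2 | 4-methoxyphenylacetaldehyde | O=CCc1ccc(OC)cc1 | starting material
3 | lithium methoxyacetylide (formed in situ) | COC#C[Li] | intermediate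
4 | 4-methoxy-1-(4-methoxyphenyl)but-3-yn-2-ol (racemic) | COC#CC(O)Cc1ccc(OC)cc1 | intermediate
5 | triethyl{[4-methoxy-1-(4-methoxyphenyl)but-3-yn-2-yl]oxy}silane (racemic) | COC#CC(O[Si](CC)(CC)CC)Cc1ccc(OC)cc1 | intermediate
6 | prenyl bromide | CC(C)=CCBr | starting material
7 | ethynyltrimethylsilane | C#C[Si](C)(C)C | starting material
8 | (trimethylsilylethynyl)magnesium bromide (formed in situ) | C[Si](C)(C)C#C[Mg]Br | intermediate
9 | trimethyl(5-methylhex-4-en-1-yn-1-yl)silane | CC(C)=CCC#C[Si](C)(C)C | intermediate
10 | 5-methylhex-4-en-1-yne | C#CCC=C(C)C | intermediate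
11 | (5-methylhex-4-en-1-yn-1-yl)lithium (formed in situ) | [Li]C#CCC=C(C)C | intermediate
12 | lithium 5-methylhex-4-en-1-yn-1-olate (formed in situ) | [Li]OC#CCC=C(C)C | intermediate
13 | triisopropyl[(5-methylhex-4-en-1-yn-1-yl)oxy]silane | CC(C)=CCC#CO[Si](C(C)C)(C(C)C)C(C)C | intermediate
14 | acetyl chloride | CC(Cl)=O | starting material
15 | ketene (formed in situ) | C=C=O | intermediate
16 | 2-(3-methylbut-2-en-1-yl)-3-(triisopropylsilyloxy)cyclobut-2-en-1-one | O=C1CC(O[Si](C(C)C)(C(C)C)C(C)C)=C1CC=C(C)C | intermediate
17 | vinylketene, 2-prenyl-3-(triisopropylsilyloxy)buta-1,3-dien-1-one (formed in situ) | O=C=C(CC=C(C)C)C(=C)O[Si](C(C)C)(C(C)C)C(C)C | intermediate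
18 | vinylcyclobutenone, 3-methoxy-2-[2-(4-methoxyphenyl)-1-(triethylsilyloxy)ethyl]-4-prenyl-4-[1-(triisopropylsilyloxy)vinyl]cyclobut-2-en-1-one, diastereomer mixture (formed in situ) | O=C1C(C(O[Si](CC)(CC)CC)Cc2ccc(OC)cc2)=C(OC)C1(CC=C(C)C)C(=C)O[Si](C(C)C)(C(C)C)C(C)C | intermediate
19 | dienylketene, 3-methoxy-2-[2-(4-methoxyphenyl)-1-(triethylsilyloxy)ethyl]-4-prenyl-5-(triisopropylsilyloxy)hexa-1,3,5-trien-1-one (formed in situ) | O=C=C(C(O[Si](CC)(CC)CC)Cc1ccc(OC)cc1)C(OC)=C(CC=C(C)C)C(=C)O[Si](C(C)C)(C(C)C)C(C)C | intermediate
20 | cyclohexa-2,4-dien-1-one tautomer of 21 (formed in situ) | O=C1CC(O[Si](C(C)C)(C(C)C)C(C)C)=C(CC=C(C)C)C(OC)=C1C(O[Si](CC)(CC)CC)Cc2ccc(OC)cc2 | intermediate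
21 | 3-methoxy-2-[2-(4-methoxyphenyl)-1-(triethylsilyloxy)ethyl]-4-prenyl-5-(triisopropylsilyloxy)phenol (racemic) | COc1ccc(CC(O[Si](CC)(CC)CC)c2c(O)cc(O[Si](C(C)C)(C(C)C)C(C)C)c(CC=C(C)C)c2OC)cc1 | intermediate
22 | 2-[1-hydroxy-2-(4-methoxyphenyl)ethyl]-3-methoxy-4-prenyl-5-(triisopropylsilyloxy)phenol (racemic) | COc1ccc(CC(O)c2c(O)cc(O[Si](C(C)C)(C(C)C)C(C)C)c(CC=C(C)C)c2OC)cc1 | intermediate
23 | 1-[2-hydroxy-6-methoxy-5-prenyl-4-(triisopropylsilyloxy)phenyl]-2-(4-methoxyphenyl)ethan-1-one | COc1ccc(CC(=O)c2c(O)cc(O[Si](C(C)C)(C(C)C)C(C)C)c(CC=C(C)C)c2OC)cc1 | intermediate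
24 | 1-[2,4-dihydroxy-6-methoxy-5-prenylphenyl]-2-(4-methoxyphenyl)ethan-1-one | COc1ccc(CC(=O)c2c(O)cc(O)c(CC=C(C)C)c2OC)cc1 | intermediate
25 | ortho-quinone methide from 24 (C8a=O, C4a=CH–CH=CMe2; formed in situ) | COc1ccc(CC(=O)C2=C(OC)C(=CC=C(C)C)C(=O)C=C2O)cc1 | intermediate
26 | 1-(7-hydroxy-5-methoxy-2,2-dimethyl-2H-chromen-6-yl)-2-(4-methoxyphenyl)ethan-1-one (CNP0179220.0) | COc1ccc(CC(=O)c2c(O)cc3c(c2OC)C=CC(C)(C)O3)cc1 | target

Total step count: 11. The route is convergent: steps 1–2 make the ynol ether, steps 3–6 make the cyclobutenone, and steps 7–11 join and finish.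
Longest linear sequence: 9 steps (steps 3–11, from prenyl bromide and ethynyltrimethylsilane).

Steps most likely to fail

Step 7.
- What may go wrong: the donor-substituted cyclobutenone may open only at temperatures at which the vinylketene oligomerises. At those temperatures the freshly formed ortho-hydroxybenzylic silyl ether may also lose silanol.
- Fallback: it sets out from 4 and 6 and comes back at 24, and it builds the arene by [4+2] cycloaddition and aromatisation instead.
- Dienophile: carbinol 4 is oxidised with MnO2 to the ynone 4-methoxy-1-(4-methoxyphenyl)but-3-yn-2-one F1.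
- Diene: methyl acetoacetate is alkylated at its γ-carbon with 6 (NaH, then n-BuLi, THF, 0 °C) to methyl 7-methyl-3-oxooct-6-enoate F2. This is silylated (Me3SiCl, Et3N) to methyl 7-methyl-3-(trimethylsilyloxy)octa-2,6-dienoate F3. A second silylation (LiN(iPr)2, Me3SiCl, −78 °C) gives 1-methoxy-7-methyl-1,3-bis(trimethylsilyloxy)octa-1,3,6-triene F4.
- Cycloaddition: warming F4 with F1 in toluene should join the nucleophilic C4 terminus of the diene to the methoxy-bearing β-carbon of the ynone, and the ketene acetal carbon to the α-carbon. This gives the cyclohexa-1,4-diene cycloadduct F5.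
- Aromatisation: F5 collapses with loss of its mixed silyl ketal to the C8a trimethylsilyl ether of the deoxybenzoin F6. Dilute acid work-up then gives 24 with the same oxygen pattern.

Step 6.
- What may go wrong: ketene released from the acid chloride and the amine may dimerise, or acylate the product, faster than the siloxyalkyne captures it. The ammonium salt may also protonate the siloxyalkyne.
- Fallback: it sets out from 13 and comes back at 16. Dichloroketene F7 is generated without amine (Cl3CCOCl, Zn–Cu couple, Et2O) and is a much more reactive ketenophile partner. It should give 4,4-dichloro-2-(3-methylbut-2-en-1-yl)-3-(triisopropylsilyloxy)cyclobut-2-en-1-one F8.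
- Return to the route: reductive dechlorination of F8 (Zn, AcOH, TMEDA, EtOH, 0 °C) gives 16.

Step 8.
- What may go wrong: once the carbinol is free next to an unprotected phenol, loss of water through a quinone methide toward the stilbene may compete. Partial loss of the aryl silyl ether may compete as well. Both would also undermine step 9.
- Fallback: it sets out from 21 and comes back at 24. The C7 phenol is masked first (TBSOTf, 2,6-lutidine, CH2Cl2) to give the tris-silyl ether F9.
- Carbinol release and oxidation: buffered HF·pyridine then frees the carbinol as the bis(aryl silyl ether) alcohol F10, which has no phenol that could expel water. With no free phenol present, Dess–Martin periodinane with NaHCO3 can be used to give the bis-silylated ketone F11.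
- Return to the route: Bu4NF/AcOH removes both aryl silyl groups at once to give 24.

Further compounds
F1 | step 7 | 4-methoxy-1-(4-methoxyphenyl)but-3-yn-2-one | COC#CC(=O)Cc1ccc(OC)cc1
F2 | step 7 | methyl 7-methyl-3-oxooct-6-enoate | COC(=O)CC(=O)CCC=C(C)C
F3 | step 7 | methyl 7-methyl-3-(trimethylsilyloxy)octa-2,6-dienoate | COC(=O)C=C(O[Si](C)(C)C)CCC=C(C)C
F4 | step 7 | 1-methoxy-7-methyl-1,3-bis(trimethylsilyloxy)octa-1,3,6-triene | COC(O[Si](C)(C)C)=CC(O[Si](C)(C)C)=CCC=C(C)C
F5 | step 7 | cyclohexa-1,4-diene cycloadduct of F1 and F4 | COC1(O[Si](C)(C)C)C=C(O[Si](C)(C)C)C(CC=C(C)C)C(OC)=C1C(=O)Cc2ccc(OC)cc2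
F6 | step 7 | 1-[2-hydroxy-6-methoxy-5-prenyl-4-(trimethylsilyloxy)phenyl]-2-(4-methoxyphenyl)ethan-1-one | COc1ccc(CC(=O)c2c(O)cc(O[Si](C)(C)C)c(CC=C(C)C)c2OC)cc1
F7 | step 6 | dichloroketene | ClC(Cl)=C=O
F8 | step 6 | 4,4-dichloro-2-(3-methylbut-2-en-1-yl)-3-(triisopropylsilyloxy)cyclobut-2-en-1-one | O=C1C(Cl)(Cl)C(O[Si](C(C)C)(C(C)C)C(C)C)=C1CC=C(C)C
F9 | step 8 | C7 tert-butyldimethylsilyl ether of 21 (racemic) | COc1ccc(CC(O[Si](CC)(CC)CC)c2c(O[Si](C)(C)C(C)(C)C)cc(O[Si](C(C)C)(C(C)C)C(C)C)c(CC=C(C)C)c2OC)cc1
F10 | step 8 | 1-[2-(tert-butyldimethylsilyloxy)-6-methoxy-5-prenyl-4-(triisopropylsilyloxy)phenyl]-2-(4-methoxyphenyl)ethan-1-ol (racemic) | COc1ccc(CC(O)c2c(O[Si](C)(C)C(C)(C)C)cc(O[Si](C(C)C)(C(C)C)C(C)C)c(CC=C(C)C)c2OC)cc1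
F11 | step 8 | 1-[2-(tert-butyldimethylsilyloxy)-6-methoxy-5-prenyl-4-(triisopropylsilyloxy)phenyl]-2-(4-methoxyphenyl)ethan-1-one | COc1ccc(CC(=O)c2c(O[Si](C)(C)C(C)(C)C)cc(O[Si](C(C)C)(C(C)C)C(C)C)c(CC=C(C)C)c2OC)cc1
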